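Remark on the chemistry: the target has no stereocentre, so no descriptors are needed. Ring positions of all intermediates are given in flavone numbering (O1, C2, C3, C4, C4a, C5 to C8, C8a; ring B primed).

## Analysis of the target

The target is a flavonol: ring A (C4a, C5–C8, C8a) is fused to the 3-hydroxy-4-pyranone ring C (O1, C2, C3, C4), and ring B is a 4-hydroxy-3-methoxyphenyl group on C2. There is no stereocentre and no olefin geometry to set, so the whole problem is one of regiochemistry. Ring A is fully differentiated: C5 carries a hydroxyl chelated to the C4 carbonyl, C6 is unsubstituted, C7 carries the 3-methylbut-2-enyl (prenyl) ether and C8 a methoxy group. The prenyl ether does not survive hydrogenolysis, Lewis or protic acid, or strong heating, so it must go onto O7 alone and late, while O3, O5 and O4' end up free. The 3-hydroxy-4-pyranone is also sensitive: it is degraded by air in base, and under hot acid a 5-hydroxy-7,8-dioxygenated flavone can isomerise to the 6,7-pattern by ring opening (Wessely–Moser). The difficulty is therefore twofold: placing the acyl carbon C4 on a ring A carbon flanked by two different oxygens, and telling O5 from O8a and O7 from the other hydroxyls. The strategy rests on one feature: C5 (oxygen) and C4a (acyl carbon C4) are neighbours, and C8a next to C4a bears oxygen. An aryne across C4a–C5, polarised by the C8a oxygen, can thus take up oxygen at C5 and the acyl carbon at C4a in one event. Such an aryne derives from a mirror-symmetric 3,4,5-trioxygenated phenol, so its precursor raises no regiochemical question.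

## Retrosynthetic reasoning

**O7–prenyl bond and the acetates.** The last bonds cut are the three ester C–O bonds of triacetate 28 and, before that, the O7–prenyl bond, leading to tetraacetate 25 and prenyl bromide (26). The allylic ether is installed last because every method that removes a benzyl or methyl ether would destroy it; the acetates are chosen because ammonolysis removes them. The cut is made at 25 and not at the free tetrol 24 because in 24 the hydroxyls on C7, C4' and C3 are too close in acidity. In 25 only the acetate on O7, the ester of the most acidic hydroxyl, is lost to carbonate, so phenoxide 27 forms and is alkylated alone.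

**Global deprotection.** Tetraacetate 25 comes from tetrol 24 by acetylation, and 24 from the protected flavone 23 by one Lewis-acid operation that breaks three O–benzyl bonds and the O5–methyl bond. The O5 methyl is the only methyl ether peri to the C4 carbonyl, so chelation removes it while the C8 and C3' methoxy groups of the target stay.

**Ring C.** Flavone 23 is opened at O1–C2 and C2–C3, the Baker–Venkataraman disconnection. β-Diketone 22 arises from aryl ester 21 by aroyl transfer from O8a to the ketone α-carbon C3. Ester 21 comes from phenol 16 and acid 19 through acid chloride 20, and 19 from vanillin (17) via aldehyde 18. A chalcone route is avoided because the oxidative chalcone-to-flavonol closure gives aurones when the position corresponding to C5 is substituted. With the C3 oxygen already in the ketone side chain, ring C needs no redox adjustment. The cyclodehydration must close through O8a only, which the methyl group on O5 guarantees.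

**Exchange of roles of O5 and O8a.** The key step delivers the free hydroxyl on C5, but ring closure needs it on C8a. Phenol 16 therefore comes from 15 by cleaving the benzyl ether ortho to the ketone (O8a), and 15 from ketone 14 by methylating O5. The O8a–benzyl bond is the place to cut because it is the only benzyl ether able to chelate the carbonyl group, which sets it apart from the benzyl ethers on O7 and in the side chain.

**Key disconnection.** Ketone 14 is cut at two bonds on adjacent ring carbons, C5–O and C4a–C4. Both form at once when aryne 12, released by fluoride from silyl triflate 10, inserts into the C–O bond of benzyloxyacetic acid (11) by way of hemiketal 13. This is preferred to a Friedel–Crafts or Fries acylation of phenol 6 because it needs no Lewis acid in the presence of the benzyl ethers. The acid partner also brings in C4, C3 and the C3 oxygen at the right oxidation level. The forward reaction must put oxygen on C5 and carbon on C4a, not the reverse; the benzyloxy group on C8a controls this.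

**Aryne precursor.** Silyl triflate 10 is traced to bromophenol 7: O-silylation (8), bromine–lithium exchange with a retro-Brook shift (9), then triflation. Bromophenol 7 comes from phenol 6 by monobromination. Phenol 6 has a mirror plane through C1 and C4, its ortho positions are equivalent and its para position is blocked. Bromine, and then silicon, can only land on the carbon that becomes C4a.

**Symmetric phenol.** Phenol 6 comes from aldehyde 4 by Baeyer–Villiger oxidation through formate 5. Aldehyde 4 comes from ester 2 by reduction to alcohol 3 and reoxidation, and 2 from methyl 3,5-dihydroxy-4-methoxybenzoate (1) by benzylation. The carboxyl carbon of 1 is exchanged for the oxygen that later leaves as triflate; the methoxy group of 1 is the C8 methoxy group of the target.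

## Alternatives that were turned down

**Alternative 1:** Ring A is disconnected at C5–C6. The precursor is pyranone A1, in which rings B and C are complete, C4a carries an ester (drawn as the methyl ester) and C8a a 1-methoxy-2-oxopropyl chain. Two equivalents of LiN(iPr)2 would form the dienolate, whose terminal carbon (future C6) attacks the ester carbon (future C5) in a Claisen-type six-membered closure. Enolisation then aromatises ring A to give A2.
- For: the step is biomimetic and closes a ring. A2 emerges with O7 free and acidic, O5 chelated, and O3 and O4' masked, so prenylation would be direct. On this point it is stronger than the chosen strategy, which needs an acetate relay to single out O7.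
- Against: A1 is a pentasubstituted pyranone. C2, C4a and C8a each need their own C–C bond formation on an electron-poor heterocycle, and no short assembly is apparent.
- Against: the terminal methyl must be deprotonated next to a far more acidic C8–H, and amide base or dianion can add to C2 of the pyranone.
- Against: the two methoxymethyl ethers of the prenylated product must be removed with acid, the condition the prenyl ether tolerates worst.
- Comparison: the chosen strategy offers instead a six-step, regiochemically trivial precursor and a non-acidic final deprotection.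

**Alternative 2:** Ring C is disconnected at C3–C4. Dialdehyde A3 is a ring A benzaldehyde whose O8a is etherified with an α-aryl-α-formylmethyl unit and whose O7 already bears the prenyl group. SmI2 would reduce the aryl aldehyde to a ketyl, which adds to the tethered aldehyde and closes ring C as flavan-3,4-diol A4 (diastereomer mixture).
- For: single-electron conditions are neutral and tolerate the prenyl ether. This is the only plan that carries the ether from an early stage, and there it is stronger than the chosen strategy, which must differentiate O7 late. Ring C also closes in the key step.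
- Against: A4 is at the wrong oxidation level. Three stereocentres (C2, C3, C4) are made only to be destroyed, and a four-electron oxidation must follow on an electron-rich molecule with an oxidisable trisubstituted olefin.
- Against: the aliphatic aldehyde of A3 is α-aryloxy and α-aryl substituted. It enolises easily, and its ketyl can expel the ring A phenoxide by reductive C–O cleavage in competition with coupling.
- Against: the O8a ether of A3 is flanked by formyl and methoxy groups and is hard to make, and the methoxymethyl groups again need acid with the prenyl ether present.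
- Comparison: the chosen route installs C4 as a ketone and C3 with its oxygen directly, with no stereocentres and no redox correction.

**Alternative 3:** Ring C is disconnected at C4a–C4, C4–C3 and O1–C2. ortho-Iodophenol A5, arylacetylene A6 and a carbonylating atmosphere would combine under zerovalent palladium (from PdCl2(PPh3)2 in diethylamine). The sequence is oxidative addition, carbonyl insertion, coupling to the ynone and 6-endo closure by the phenoxide, giving flavone A7.
- For: it is the most convergent plan, with three bonds and ring C formed from two halves of similar size. On bond count and convergence it is clearly stronger than the chosen key step (two bonds, no ring).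
- Against: A7 lacks the C3 oxygen, so a separate C3 hydroxylation of an electron-rich 5-alkoxyflavone must follow.
- Against: A5 needs iodine on C4a between two oxygenated carbons, in a ring whose other free position (C6) is electronically at least as reactive, with no symmetry to help.
- Against: oxidative addition into so hindered and electron-rich an iodide is slow, and 5-exo closure to an aurone competes.
- Against: the end game from three benzyl ethers is no shorter than in the chosen route.
- Comparison: the chosen strategy gives up convergence but brings the C3 oxygen in with the acid partner and takes its regiochemistry from a symmetric phenol.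

Key step: step 7

## Route

Step 1
Reactants: 1 methyl 3,5-dihydroxy-4-methoxybenzoate
Product: 2 methyl 3,5-bis(benzyloxy)-4-methoxybenzoate
Conditions: BnBr, K2CO3, DMF, 60 °C
Reagents that add atoms: benzyl bromide, BrCc1ccccc1
Why: Williamson etherification of both phenols; the methyl ester and the flanked methoxy group are inert to K2CO3 in DMF.

Step 2
Reactants: 2 methyl 3,5-bis(benzyloxy)-4-methoxybenzoate
Product: 3 [3,5-bis(benzyloxy)-4-methoxyphenyl]methanol
Conditions: LiAlH4, THF, 0 °C → rt
Reagents that add atoms: none
Why: Hydride reduction of the benzoate ester to the benzylic alcohol; benzyl and methyl aryl ethers are untouched by LiAlH4.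

Step 3
Reactants: 3 [3,5-bis(benzyloxy)-4-methoxyphenyl]methanol
Product: 4 3,5-bis(benzyloxy)-4-methoxybenzaldehyde
Conditions: MnO2, CH2Cl2, rt
Reagents that add atoms: none
Why: Heterogeneous MnO2 oxidation is selective for benzylic alcohols and should stop cleanly at the aldehyde.

Step 4
Reactants: 4 3,5-bis(benzyloxy)-4-methoxybenzaldehyde
Product: 6 3,5-bis(benzyloxy)-4-methoxyphenol, via aryl formate 5 (not isolated)
Conditions: mCPBA, CH2Cl2, 0 °C → rt; then KOH, MeOH, 0 °C; aq. HCl work-up
Reagents that add atoms: meta-chloroperoxybenzoic acid (mCPBA), OOC(=O)c1cccc(Cl)c1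
Why: Baeyer–Villiger (Dakin-type) oxidation: in the Criegee adduct the electron-rich trialkoxyaryl group migrates to oxygen to give formate 5, which methanolic KOH cleaves. The resulting phenol 6 is mirror-symmetric, which makes the next step regiochemically trivial.

Step 5
Reactants: 6 3,5-bis(benzyloxy)-4-methoxyphenol
Product: 7 3,5-bis(benzyloxy)-2-bromo-4-methoxyphenol
Conditions: NBS (1.0 equiv), CH2Cl2, −78 → 0 °C
Reagents that add atoms: N-bromosuccinimide, O=C1CCC(=O)N1Br
Why: Electrophilic aromatic bromination of a phenol whose para position is blocked and whose two ortho positions are equivalent, so one equivalent of NBS can give only one monobromide. The benzyl rings are far less activated and ionic low-temperature conditions avoid benzylic bromination.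

Step 6
Reactants: 7 3,5-bis(benzyloxy)-2-bromo-4-methoxyphenol
Product: 10 3,5-bis(benzyloxy)-4-methoxy-2-(trimethylsilyl)phenyl trifluoromethanesulfonate, via aryl silyl ether 8 (not isolated), via lithium silylphenoxide 9 (not isolated)
Conditions: (Me3Si)2NH, THF, 70 °C, then evaporate; n-BuLi, THF, −100 → −80 °C; Tf2O, −100 → −78 °C
Reagents that add atoms: hexamethyldisilazane, C[Si](C)(C)N[Si](C)(C)C; trifluoromethanesulfonic anhydride, O=S(=O)(OS(=O)(=O)C(F)(F)F)C(F)(F)F
Why: O-Silylation gives 8; bromine–lithium exchange at −100 °C is faster than benzylic deprotonation, and the aryllithium takes silicon from the neighbouring oxygen (retro-Brook 1,3-shift) to give phenoxide 9, which Tf2O traps. This is the standard sequence for ortho-silylaryl triflates, including ones with a 3-alkoxy group.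

Step 7
Reactants: 10 3,5-bis(benzyloxy)-4-methoxy-2-(trimethylsilyl)phenyl trifluoromethanesulfonate; 11 benzyloxyacetic acid
Product: 14 2-(benzyloxy)-1-[2,4-bis(benzyloxy)-6-hydroxy-3-methoxyphenyl]ethan-1-one, via aryne 12 (not isolated), via benzoxetene hemiketal 13 (not isolated)
Conditions: 11 (1.5 equiv), CsF (4 equiv), THF, 125 °C, sealed tube
Reagents that add atoms: none
Why: This is the fluoride-induced insertion of an aryne into the C–O bond of a carboxylic acid, a known reaction type that gives ortho-hydroxyaryl ketones. CsF removes the silyl group of 10 and triflate leaves, releasing aryne 12 with its triple bond between the future C5 and C4a. The carboxylate of 11 adds through oxygen to C5, the terminus remote from the benzyloxy group on C8a: that inductively withdrawing oxygen distorts the aryne so that C5 is the more electrophilic carbon, and the negative charge developing at C4a lies next to the C8a–O bond that stabilises it. The aryl anion at C4a then attacks the ester carbonyl in a 4-exo-trig closure to hemiketal 13, a transient four-membered ring that is not part of the target and opens at once by C–O cleavage to the chelated ortho-acylphenoxide; no ring of the target is closed and no stereocentre is formed. Two selectivities are needed. The first is the regiochemistry of addition, secured by the C8a oxygen directly beside the triple bond, against which the more remote alkoxy groups on C7 and C8 are weak perturbations. The second is acyl capture rather than protonation of the aryl anion, favoured because the capture is intramolecular and because in hot THF with excess CsF the acid is present largely as its cesium salt. Fluoride leaves the benzyl ethers and the α-benzyloxy ketone untouched, which a Lewis-acid acylation of the phenol would not guarantee.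

Step 8
Reactants: 14 2-(benzyloxy)-1-[2,4-bis(benzyloxy)-6-hydroxy-3-methoxyphenyl]ethan-1-one
Product: 15 2-(benzyloxy)-1-[2,4-bis(benzyloxy)-3,6-dimethoxyphenyl]ethan-1-one
Conditions: MeI, K2CO3, DMF, 40 °C
Reagents that add atoms: iodomethane, CI
Why: Williamson O-methylation of the chelated phenol; K2CO3 does not enolise the α-alkoxy ketone. The methyl group masks O5 as the one ether that the final boron Lewis acid removes by chelation to the C4 carbonyl.

Step 9
Reactants: 15 2-(benzyloxy)-1-[2,4-bis(benzyloxy)-3,6-dimethoxyphenyl]ethan-1-one
Product: 16 2-(benzyloxy)-1-[4-(benzyloxy)-2-hydroxy-3,6-dimethoxyphenyl]ethan-1-one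
Conditions: MgBr2·OEt2 (3 equiv), toluene/Et2O, 80 °C; aq. NH4Cl
Reagents that add atoms: none
Why: Chelation-controlled cleavage of a benzyl aryl ether ortho to a carbonyl group: magnesium bridges the ketone oxygen and O8a, and bromide attacks the benzylic carbon to release the magnesium phenoxide. Benzyl is displaced far more readily than the methyl on O5; the benzyl ether on O7 cannot chelate, and the side-chain benzyl ether would have to expel an alkoxide.

Step 10
Reactants: 17 vanillin
Product: 18 4-(benzyloxy)-3-methoxybenzaldehyde
Conditions: BnBr, K2CO3, DMF, rt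
Reagents that add atoms: benzyl bromide, BrCc1ccccc1
Why: Williamson etherification of the single phenol of vanillin.

Step 11
Reactants: 18 4-(benzyloxy)-3-methoxybenzaldehyde
Product: 19 4-(benzyloxy)-3-methoxybenzoic acid
Conditions: NaClO2, NaH2PO4, 2-methylbut-2-ene, t-BuOH/H2O, rt
Reagents that add atoms: sodium chlorite, [Na+].[O-]Cl=O
Why: Pinnick oxidation of the aldehyde to the acid; the alkene scavenges hypochlorous acid and so protects the electron-rich ring from chlorination.

Step 12
Reactants: 19 4-(benzyloxy)-3-methoxybenzoic acid; 16 2-(benzyloxy)-1-[4-(benzyloxy)-2-hydroxy-3,6-dimethoxyphenyl]ethan-1-one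
Product: 21 3-(benzyloxy)-6-[2-(benzyloxy)acetyl]-2,5-dimethoxyphenyl 4-(benzyloxy)-3-methoxybenzoate, via acid chloride 20 (not isolated)
Conditions: (COCl)2, DMF (cat.), CH2Cl2, 0 °C → rt, evaporate; then 16, Et3N, DMAP (cat.), CH2Cl2, 0 °C → rt
Reagents that add atoms: none
Why: Acid chloride formation under DMF catalysis, then DMAP-catalysed O-acylation of the hindered, hydrogen-bonded phenol. The aroyl group is thereby placed on O8a for intramolecular transfer.

Step 13
Reactants: 21 3-(benzyloxy)-6-[2-(benzyloxy)acetyl]-2,5-dimethoxyphenyl 4-(benzyloxy)-3-methoxybenzoate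
Product: 23 3,7-bis(benzyloxy)-2-[4-(benzyloxy)-3-methoxyphenyl]-5,8-dimethoxy-4H-chromen-4-one, via β-diketone 22 (not isolated)
Conditions: LiN(SiMe3)2 (3 equiv), THF, −78 °C → rt; AcOH quench, evaporate; then AcOH, H2SO4 (cat.), 60 °C
Reagents that add atoms: none
Why: Baker–Venkataraman rearrangement: the ketone enolate attacks the neighbouring aryl ester through a six-membered transition state and forms C2–C3 (diketone 22). Acid then closes ring C by 6-exo-trig attack of the O8a hydroxyl on the aroyl carbonyl, followed by dehydration. Because O5 is methylated, only O8a can close, so only the 5,7,8-oxygenated isomer can form.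

Step 14
Reactants: 23 3,7-bis(benzyloxy)-2-[4-(benzyloxy)-3-methoxyphenyl]-5,8-dimethoxy-4H-chromen-4-one
Product: 24 3,5,7-trihydroxy-2-(4-hydroxy-3-methoxyphenyl)-8-methoxy-4H-chromen-4-one
Conditions: BCl3 (excess), pentamethylbenzene, CH2Cl2, −78 → 0 °C; H2O quench
Reagents that add atoms: none
Why: BCl3 cleaves the three benzyl ethers, with pentamethylbenzene trapping the benzyl cation so that C6 of the electron-rich ring A is not benzylated. It also removes the O5 methyl group through the six-membered boron chelate with the C4 carbonyl, a standard selective 5-O-demethylation of flavones. The non-chelated methoxy groups on C8 and C3' should react much more slowly at this temperature.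

Step 15
Reactants: 24 3,5,7-trihydroxy-2-(4-hydroxy-3-methoxyphenyl)-8-methoxy-4H-chromen-4-one
Product: 25 2-[4-(acetyloxy)-3-methoxyphenyl]-8-methoxy-4-oxo-4H-chromene-3,5,7-triyl triacetate
Conditions: Ac2O, pyridine, DMAP (cat.), rt → 50 °C
Reagents that add atoms: acetic anhydride, CC(=O)OC(C)=O
Why: Exhaustive acetylation, with DMAP to drive the chelated 5-hydroxyl; it turns the four hydroxyls into esters of graded lability.

Step 16
Reactants: 25 2-[4-(acetyloxy)-3-methoxyphenyl]-8-methoxy-4-oxo-4H-chromene-3,5,7-triyl triacetate; 26 prenyl bromide
Product: 28 2-[4-(acetyloxy)-3-methoxyphenyl]-8-methoxy-7-[(3-methylbut-2-en-1-yl)oxy]-4-oxo-4H-chromene-3,5-diyl diacetate, via O7-deacetylated phenol 27 (not isolated)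
Conditions: 26 (1.2 equiv), K2CO3, KI (cat.), acetone, reflux
Reagents that add atoms: none
Why: Selective 7-O-alkylation of a flavonol peracetate, a known reaction type: the acetate on O7 is the ester of the most acidic hydroxyl (vinylogous acid para to the C4 carbonyl) and is the first to be cleaved by carbonate. The phenoxide of 27 is then alkylated in situ by the allylic bromide (Williamson), while the remaining acetates keep O3, O5 and O4' blocked.

Step 17
Reactants: 28 2-[4-(acetyloxy)-3-methoxyphenyl]-8-methoxy-7-[(3-methylbut-2-en-1-yl)oxy]-4-oxo-4H-chromene-3,5-diyl diacetate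
Product: 29 3,5-dihydroxy-2-(4-hydroxy-3-methoxyphenyl)-8-methoxy-7-[(3-methylbut-2-en-1-yl)oxy]-4H-chromen-4-one
Conditions: NH3 (7 M in MeOH), THF, 0 °C → rt, argon
Reagents that add atoms: none
Why: Ammonolysis of the three aryl and enol acetates under mild, non-acidic conditions to which the prenyl ether is inert; exclusion of air protects the flavonol anion from oxidation.

## Compound list

1 | methyl 3,5-dihydroxy-4-methoxybenzoate | COC(=O)c1cc(O)c(OC)c(O)c1 | starting material
2 | methyl 3,5-bis(benzyloxy)-4-methoxybenzoate | COC(=O)c1cc(OCc2ccccc2)c(OC)c(OCc2ccccc2)c1 | intermediate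
3 | [3,5-bis(benzyloxy)-4-methoxyphenyl]methanol | OCc1cc(OCc2ccccc2)c(OC)c(OCc2ccccc2)c1 | intermediate
4 | 3,5-bis(benzyloxy)-4-methoxybenzaldehyde | O=Cc1cc(OCc2ccccc2)c(OC)c(OCc2ccccc2)c1 | intermediate
5 | 3,5-bis(benzyloxy)-4-methoxyphenyl formate | O=COc1cc(OCc2ccccc2)c(OC)c(OCc2ccccc2)c1 | intermediate
6 | 3,5-bis(benzyloxy)-4-methoxyphenol | Oc1cc(OCc2ccccc2)c(OC)c(OCc2ccccc2)c1 | intermediate
7 | 3,5-bis(benzyloxy)-2-bromo-4-methoxyphenol | Oc1cc(OCc2ccccc2)c(OC)c(OCc2ccccc2)c1Br | intermediate
8 | [3,5-bis(benzyloxy)-2-bromo-4-methoxyphenoxy]trimethylsilane | C[Si](C)(C)Oc1cc(OCc2ccccc2)c(OC)c(OCc2ccccc2)c1Br | intermediate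
9 | lithium 3,5-bis(benzyloxy)-4-methoxy-2-(trimethylsilyl)phenolate | [Li+].[O-]c1cc(OCc2ccccc2)c(OC)c(OCc2ccccc2)c1[Si](C)(C)C | intermediate
10 | 3,5-bis(benzyloxy)-4-methoxy-2-(trimethylsilyl)phenyl trifluoromethanesulfonate | C[Si](C)(C)c1c(OS(=O)(=O)C(F)(F)F)cc(OCc2ccccc2)c(OC)c1OCc1ccccc1 | intermediate
11 | benzyloxyacetic acid | OC(=O)COCc1ccccc1 | starting material
12 | 3,5-bis(benzyloxy)-4-methoxybenzyne (triple bond between the former triflate and silyl carbons) | C1#CC(OCc2ccccc2)=C(OC)C(OCc2ccccc2)=C1 | intermediate
13 | 3,5-bis(benzyloxy)-2-[(benzyloxy)methyl]-4-methoxy-2H-benzo[b]oxet-2-ol (formed as its cesium alkoxide) | OC1(COCc2ccccc2)Oc2cc(OCc3ccccc3)c(OC)c(OCc3ccccc3)c21 | intermediate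
14 | 2-(benzyloxy)-1-[2,4-bis(benzyloxy)-6-hydroxy-3-methoxyphenyl]ethan-1-one | O=C(COCc1ccccc1)c1c(O)cc(OCc2ccccc2)c(OC)c1OCc1ccccc1 | intermediate
15 | 2-(benzyloxy)-1-[2,4-bis(benzyloxy)-3,6-dimethoxyphenyl]ethan-1-one | O=C(COCc1ccccc1)c1c(OC)cc(OCc2ccccc2)c(OC)c1OCc1ccccc1 | intermediate
16 | 2-(benzyloxy)-1-[4-(benzyloxy)-2-hydroxy-3,6-dimethoxyphenyl]ethan-1-one | O=C(COCc1ccccc1)c1c(OC)cc(OCc2ccccc2)c(OC)c1O | intermediate
17 | vanillin (4-hydroxy-3-methoxybenzaldehyde) | COc1cc(C=O)ccc1O | starting material
18 | 4-(benzyloxy)-3-methoxybenzaldehyde | COc1cc(C=O)ccc1OCc1ccccc1 | intermediate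
19 | 4-(benzyloxy)-3-methoxybenzoic acid | COc1cc(C(=O)O)ccc1OCc1ccccc1 | intermediate
20 | 4-(benzyloxy)-3-methoxybenzoyl chloride | COc1cc(C(=O)Cl)ccc1OCc1ccccc1 | intermediate
21 | 3-(benzyloxy)-6-[2-(benzyloxy)acetyl]-2,5-dimethoxyphenyl 4-(benzyloxy)-3-methoxybenzoate | COc1cc(ccc1OCc1ccccc1)C(=O)Oc1c(OC)c(OCc2ccccc2)cc(OC)c1C(=O)COCc1ccccc1 | intermediate
22 | 2-(benzyloxy)-1-[4-(benzyloxy)-2-hydroxy-3,6-dimethoxyphenyl]-3-[4-(benzyloxy)-3-methoxyphenyl]propane-1,3-dione | COc1cc(ccc1OCc1ccccc1)C(=O)C(OCc1ccccc1)C(=O)c1c(O)c(OC)c(OCc2ccccc2)cc1OC | intermediate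
23 | 3,7-bis(benzyloxy)-2-[4-(benzyloxy)-3-methoxyphenyl]-5,8-dimethoxy-4H-chromen-4-one | COc1cc(ccc1OCc1ccccc1)-c1oc2c(OC)c(OCc3ccccc3)cc(OC)c2c(=O)c1OCc1ccccc1 | intermediate
24 | 3,5,7-trihydroxy-2-(4-hydroxy-3-methoxyphenyl)-8-methoxy-4H-chromen-4-one | COc1cc(-c2oc3c(OC)c(O)cc(O)c3c(=O)c2O)ccc1O | intermediate
25 | 2-[4-(acetyloxy)-3-methoxyphenyl]-8-methoxy-4-oxo-4H-chromene-3,5,7-triyl triacetate | COc1cc(-c2oc3c(OC)c(OC(C)=O)cc(OC(C)=O)c3c(=O)c2OC(C)=O)ccc1OC(C)=O | intermediate
26 | prenyl bromide (1-bromo-3-methylbut-2-ene) | CC(C)=CCBr | starting material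
27 | 2-[4-(acetyloxy)-3-methoxyphenyl]-7-hydroxy-8-methoxy-4-oxo-4H-chromene-3,5-diyl diacetate (present as its potassium phenoxide) | COc1cc(-c2oc3c(OC)c(O)cc(OC(C)=O)c3c(=O)c2OC(C)=O)ccc1OC(C)=O | intermediate
28 | 2-[4-(acetyloxy)-3-methoxyphenyl]-8-methoxy-7-[(3-methylbut-2-en-1-yl)oxy]-4-oxo-4H-chromene-3,5-diyl diacetate | COc1cc(-c2oc3c(OC)c(OCC=C(C)C)cc(OC(C)=O)c3c(=O)c2OC(C)=O)ccc1OC(C)=O | intermediate
29 | 3,5-dihydroxy-2-(4-hydroxy-3-methoxyphenyl)-8-methoxy-7-[(3-methylbut-2-en-1-yl)oxy]-4H-chromen-4-one | COc1cc(-c2oc3c(OC)c(OCC=C(C)C)cc(O)c3c(=O)c2O)ccc1O | target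

## Step count and least certain steps

Total step count: 17. Longest linear sequence: 15 steps (steps 1–9, then 12–17); steps 10 and 11 are the side branch to acid 19.

**Step 7 (key step).** The aryl anion at C4a may be protonated before it reaches the carbonyl, which would stop the reaction at O-arylation. The carboxylate may also add with reversed orientation, or the product phenoxide may be arylated by a second aryne; all three are competitions between fast steps of a very reactive intermediate. The fallback abandons the aryne and sets out from bromophenol 7 and acid 11. Acid 11 is converted (carbonyldiimidazole, then N,O-dimethylhydroxylamine hydrochloride) into the Weinreb amide 2-(benzyloxy)-N-methoxy-N-methylacetamide F1. Bromophenol 7 is treated with n-BuLi (2.2 equiv, THF, −78 °C) to give the ortho-lithiated lithium phenoxide, which is acylated by F1. Work-up gives ketone 14, where the route is rejoined.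

**Step 5.** Over-bromination or oxidation of the very electron-rich phenol to a quinone may outrun clean monobromination. The fallback sets out from phenol 6 and uses directed ortho-metalation; it also bypasses step 6. Isopropyl isocyanate with catalytic Et3N gives 3,5-bis(benzyloxy)-4-methoxyphenyl N-isopropylcarbamate F2. N-Silylation (Me3SiOTf, TMEDA), lithiation between the carbamate and the benzyloxy group (n-BuLi, TMEDA, −78 °C) and Me3SiCl give, after mild acidic work-up, 3,5-bis(benzyloxy)-4-methoxy-2-(trimethylsilyl)phenyl N-isopropylcarbamate F3. Cleavage of the carbamate with DBU and Et2NH in MeCN and triflation of the phenoxide with PhNTf2 return the route to silyl triflate 10.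

**Step 9.** Cleavage may be sluggish because the doubly ortho-substituted ketone is twisted and the side-chain ether also binds magnesium; forcing it risks concurrent loss of the O5 methyl group. The fallback sets out from ketone 14 and masks O5 with a group that is not an ether, so that only one ortho ether remains:
- TsCl, Et3N and DMAP give 3,5-bis(benzyloxy)-2-[2-(benzyloxy)acetyl]-4-methoxyphenyl 4-methylbenzenesulfonate F4.
- MgBr2·OEt2 (toluene/Et2O, 80 °C) then gives 5-(benzyloxy)-2-[2-(benzyloxy)acetyl]-3-hydroxy-4-methoxyphenyl 4-methylbenzenesulfonate F5.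
- Acylation with acid chloride 20 gives 3-(benzyloxy)-6-[2-(benzyloxy)acetyl]-2-methoxy-5-[(4-methylbenzenesulfonyl)oxy]phenyl 4-(benzyloxy)-3-methoxybenzoate F6.
- Baker–Venkataraman rearrangement and acid cyclisation as in step 13 give 3,7-bis(benzyloxy)-2-[4-(benzyloxy)-3-methoxyphenyl]-8-methoxy-4-oxo-4H-chromen-5-yl 4-methylbenzenesulfonate F7.
- KOH in MeOH removes the sulfonate to give 3,7-bis(benzyloxy)-2-[4-(benzyloxy)-3-methoxyphenyl]-5-hydroxy-8-methoxy-4H-chromen-4-one F8.
- BCl3 with pentamethylbenzene then removes only benzyl groups and rejoins the route at tetrol 24.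

**Step 14.** Demethylation at O5 may stay incomplete at a temperature low enough to spare the methoxy groups on C8 and C3', or warming may start to remove those as well. The fallback sets out from flavone 23 and separates the two events. Hydrogenolysis (H2, Pd/C, EtOAc/MeOH) removes the three benzyl groups to give 3,7-dihydroxy-2-(4-hydroxy-3-methoxyphenyl)-5,8-dimethoxy-4H-chromen-4-one F9. Chelation-controlled demethylation with AlCl3 in MeCN then cleaves only the O5 methyl group and rejoins the route at tetrol 24.

**Step 16.** A second acetate (on O4' or O3) may be lost under the basic conditions, leading to double alkylation, or the hindered 7-acetate next to the C8 methoxy group may be cleaved too slowly. The fallback sets out from tetraacetate 25 and separates deacetylation from alkylation. Thiolate-mediated removal of the 7-acetate (PhSH, imidazole, N-methylpyrrolidone, 0 °C) gives phenol 27, which is isolated. It is then etherified under neutral Mitsunobu conditions (3-methylbut-2-en-1-ol, PPh3, diisopropyl azodicarboxylate, THF), rejoining the route at triacetate 28.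

## Further compounds

F1 | step 7 | 2-(benzyloxy)-N-methoxy-N-methylacetamide | CON(C)C(=O)COCc1ccccc1
F2 | step 5 | 3,5-bis(benzyloxy)-4-methoxyphenyl N-isopropylcarbamate | CC(C)NC(=O)Oc1cc(OCc2ccccc2)c(OC)c(OCc2ccccc2)c1
F3 | step 5 | 3,5-bis(benzyloxy)-4-methoxy-2-(trimethylsilyl)phenyl N-isopropylcarbamate | CC(C)NC(=O)Oc1cc(OCc2ccccc2)c(OC)c(OCc2ccccc2)c1[Si](C)(C)C
F4 | step 9 | 3,5-bis(benzyloxy)-2-[2-(benzyloxy)acetyl]-4-methoxyphenyl 4-methylbenzenesulfonate | Cc1ccc(cc1)S(=O)(=O)Oc1cc(OCc2ccccc2)c(OC)c(OCc2ccccc2)c1C(=O)COCc1ccccc1
F5 | step 9 | 5-(benzyloxy)-2-[2-(benzyloxy)acetyl]-3-hydroxy-4-methoxyphenyl 4-methylbenzenesulfonate | Cc1ccc(cc1)S(=O)(=O)Oc1cc(OCc2ccccc2)c(OC)c(O)c1C(=O)COCc1ccccc1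
F6 | step 9 | 3-(benzyloxy)-6-[2-(benzyloxy)acetyl]-2-methoxy-5-[(4-methylbenzenesulfonyl)oxy]phenyl 4-(benzyloxy)-3-methoxybenzoate | COc1cc(ccc1OCc1ccccc1)C(=O)Oc1c(OC)c(OCc2ccccc2)cc(OS(=O)(=O)c2ccc(C)cc2)c1C(=O)COCc1ccccc1
F7 | step 9 | 3,7-bis(benzyloxy)-2-[4-(benzyloxy)-3-methoxyphenyl]-8-methoxy-4-oxo-4H-chromen-5-yl 4-methylbenzenesulfonate | COc1cc(ccc1OCc1ccccc1)-c1oc2c(OC)c(OCc3ccccc3)cc(OS(=O)(=O)c3ccc(C)cc3)c2c(=O)c1OCc1ccccc1
F8 | step 9 | 3,7-bis(benzyloxy)-2-[4-(benzyloxy)-3-methoxyphenyl]-5-hydroxy-8-methoxy-4H-chromen-4-one | COc1cc(ccc1OCc1ccccc1)-c1oc2c(OC)c(OCc3ccccc3)cc(O)c2c(=O)c1OCc1ccccc1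
F9 | step 14 | 3,7-dihydroxy-2-(4-hydroxy-3-methoxyphenyl)-5,8-dimethoxy-4H-chromen-4-one | COc1cc(-c2oc3c(OC)c(O)cc(OC)c3c(=O)c2O)ccc1O
F0 | step 16 | none | none
A1 | alternative 1 | methyl 2-(1-methoxy-2-oxopropyl)-6-[3-methoxy-4-(methoxymethoxy)phenyl]-5-(methoxymethoxy)-4-oxo-4H-pyran-3-carboxylate | COCOc1ccc(cc1OC)-c1oc(C(OC)C(C)=O)c(C(=O)OC)c(=O)c1OCOC
A2 | alternative 1 | 5,7-dihydroxy-8-methoxy-2-[3-methoxy-4-(methoxymethoxy)phenyl]-3-(methoxymethoxy)-4H-chromen-4-one | COc1cc(-c2oc3c(OC)c(O)cc(O)c3c(=O)c2OCOC)ccc1OCOC
A3 | alternative 2 | 3-methoxy-6-(methoxymethoxy)-2-{1-[3-methoxy-4-(methoxymethoxy)phenyl]-2-oxoethoxy}-4-[(3-methylbut-2-en-1-yl)oxy]benzaldehyde | O=Cc1c(OCOC)cc(OCC=C(C)C)c(OC)c1OC(C=O)c1ccc(OCOC)c(OC)c1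
A4 | alternative 2 | 8-methoxy-2-[3-methoxy-4-(methoxymethoxy)phenyl]-5-(methoxymethoxy)-7-[(3-methylbut-2-en-1-yl)oxy]chromane-3,4-diol (diastereomer mixture) | OC1c2c(OCOC)cc(OCC=C(C)C)c(OC)c2OC(c2ccc(OCOC)c(OC)c2)C1O
A5 | alternative 3 | 3,5-bis(benzyloxy)-2-iodo-6-methoxyphenol | Oc1c(I)c(OCc2ccccc2)cc(OCc2ccccc2)c1OC
A6 | alternative 3 | 1-(benzyloxy)-4-ethynyl-2-methoxybenzene | C#Cc1ccc(OCc2ccccc2)c(OC)c1
A7 | alternative 3 | 5,7-bis(benzyloxy)-2-[4-(benzyloxy)-3-methoxyphenyl]-8-methoxy-4H-chromen-4-one | COc1cc(-c2cc(=O)c3c(OCc4ccccc4)cc(OCc4ccccc4)c(OC)c3o2)ccc1OCc1ccccc1
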